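**Retrosynthetic overview**

- The strategy rests on the substitution pattern of the single benzene ring: the oxygens on C2 and C4 are meta with C3–H between them, and the carboxyl-bearing C1 lies between C2–O and the C6 side chain.
- The benzene ring, the only ring, is formed in one operation from a tert-butyl 2-diazo-3-oxo-4-methylidene ester and ethoxyacetylene. A Wolff shift makes C1–C6, a [2+2] addition makes C3–C4 and C1–C2, and a six-electron closure makes C4–C5, so the ketene carbonyl becomes C4–OH and the ynol ether gives C3–H and C2–OEt.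
- After the ring: O-methylation at C4, desilylation and oxidation to the side-chain ketone (C2′; C1′ is the benzylic CH2), then one BCl3 operation frees the C2 phenol and the acid.
- Before the ring: the diazo keto ester comes from a 2-methylidene acid by malonate half-ester homologation and diazo transfer; the acid comes from dodecanal and ethyl 2-(bromomethyl)acrylate by Zn allylation, silylation and saponification.
- A tert-butyl ester is carried instead of a methyl ester, so that the freed C2′ hydroxyl should not lactonise onto it and no basic hydrolysis of a hindered benzoate next to the ketone is needed.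

Key step: step 6

Remark: the side-chain carbinol carbon is carried as a racemate, since it becomes the C2′ ketone in step 9 and the target has no stereocentre. TBS = tert-butyldimethylsilyl.

**Route**

Step 1
Reactants: 1 dodecanal; 2 ethyl 2-(bromomethyl)acrylate
Product: 4 ethyl 4-hydroxy-2-methylidenepentadecanoate (racemic), via allylzinc bromide 3 (not isolated)
Conditions: Zn dust, THF/sat. aq. NH4Cl, 0 → 20 °C
Reagents that add atoms: none
Why: Barbier allylation, in which Zn inserts into the allylic C–Br bond and the 2-(ethoxycarbonyl)allylzinc bromide adds to the aldehyde in the buffered aqueous medium, which at room temperature should give the open γ-hydroxy ester and not the α-methylene lactone; the carbinol centre forms racemic and is oxidised later.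

Step 2
Reactants: 4 ethyl 4-hydroxy-2-methylidenepentadecanoate
Product: 5 ethyl 4-[(tert-butyldimethylsilyl)oxy]-2-methylidenepentadecanoate (racemic)
Conditions: TBSCl, imidazole, DMF, 20 °C
Reagents that add atoms: tert-butyldimethylsilyl chloride, CC(C)(C)[Si](C)(C)Cl
Why: Imidazole-promoted silylation of a secondary alcohol, which closes off lactonisation of the γ-hydroxy ester and gives an ether that should last through steps 3 to 7.

Step 3
Reactants: 5 ethyl 4-[(tert-butyldimethylsilyl)oxy]-2-methylidenepentadecanoate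
Product: 6 4-[(tert-butyldimethylsilyl)oxy]-2-methylidenepentadecanoic acid (racemic)
Conditions: LiOH·H2O, THF/H2O, 20 °C; then 1 M HCl to pH 4, 0 °C
Reagents that add atoms: lithium hydroxide, [Li+].[OH-]
Why: Ester saponification by acyl–oxygen cleavage, in which the α-branched acrylate is a poor Michael acceptor for hydroxide and the secondary TBS ether is stable to aqueous base and to brief cold acidification.

Step 4
Reactants: 6 4-[(tert-butyldimethylsilyl)oxy]-2-methylidenepentadecanoic acid; 7 potassium tert-butyl malonate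
Product: 10 tert-butyl 6-[(tert-butyldimethylsilyl)oxy]-4-methylidene-3-oxoheptadecanoate (racemic), via acyl imidazolide 8 (not isolated), via acylmalonic half ester 9 (not isolated)
Conditions: CDI, THF, 20 °C; then 7, MgCl2, Et3N, MeCN, 20 → 40 °C; 0.5 M HCl, 0 °C
Reagents that add atoms: none
Why: Masamune–Brooks homologation, in which the acyl imidazolide C-acylates the magnesium enolate of the malonate half ester and the acylmalonate loses CO2 on acidification, under near-neutral conditions that spare the silyl ether and the 1,1-disubstituted alkene.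

Step 5
Reactants: 10 tert-butyl 6-[(tert-butyldimethylsilyl)oxy]-4-methylidene-3-oxoheptadecanoate
Product: 11 tert-butyl 6-[(tert-butyldimethylsilyl)oxy]-2-diazo-4-methylidene-3-oxoheptadecanoate (racemic)
Conditions: 4-acetamidobenzenesulfonyl azide, Et3N, MeCN, 0 → 20 °C
Reagents that add atoms: 4-acetamidobenzenesulfonyl azide, CC(=O)Nc1ccc(cc1)S(=O)(=O)N=[N+]=[N-]
Why: Regitz diazo transfer to the activated methylene of a β-keto ester, which also removes the acidic CH2 and so should stabilise the polymerisation-prone alkenyl keto ester.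

Step 6
Reactants: 11 tert-butyl 6-[(tert-butyldimethylsilyl)oxy]-2-diazo-4-methylidene-3-oxoheptadecanoate; 12 ethoxyacetylene
Product: 17 tert-butyl 2-ethoxy-4-hydroxy-6-{2-[(tert-butyldimethylsilyl)oxy]tridecyl}benzoate (racemic), via vinylketene 13 (not isolated), via vinylcyclobutenone 14 (not isolated), via dienylketene 15 (not isolated), via cyclohexadienone 16 (not isolated)
Conditions: 12 (3 equiv), degassed ClCH2CH2Cl, hν (254 nm, quartz), 20 °C; then sealed vessel, 80 °C
Reagents that add atoms: none
Why: Proposed new method: Irradiation expels N2 with 1,2-shift of the alkenyl group (Wolff rearrangement, C1–C6) to give ketene 13, whose carbonyl carbon is attacked by the nucleophilic CH carbon of 12 (C3–C4) before the ester-stabilised α-carbon closes on the ethoxy-bearing carbon (C1–C2) to give cyclobutenone 14. On warming, 14 opens by reversible four-electron electrocyclic cleavage to 15, and the isomer with the alkenyl group cis to the ketene closes the benzene ring by six-electron electrocyclisation (C4–C5) to 16, which tautomerises to phenol 17. The closest known reaction type is the Danheiser benzannulation of vinylketenes from α-diazo enones with alkoxy- or siloxyalkynes; new here is the alkoxycarbonyl group on the ketene α-carbon, which should raise the electrophilicity of the ketene and so favour the first C–C bond. No stereocentre is set, since the quaternary carbon of 14 is lost on ring opening and the racemic silyloxy carbon is a spectator. The step needs regiocontrol in the [2+2] addition, secured by the polarisation of the ynol ether (nucleophilic at CH) against the ketene carbonyl carbon so that OEt ends next to the ester carbon, and it needs [2+2] to win over [4+2] addition across the O=C–C=C=O unit, for which the hindered, weakly nucleophilic tert-butyl ester carbonyl is a poor partner. Excess 12 should limit acylation of phenol 17 by ketene 13.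

Step 7
Reactants: 17 tert-butyl 2-ethoxy-4-hydroxy-6-{2-[(tert-butyldimethylsilyl)oxy]tridecyl}benzoate
Product: 18 tert-butyl 2-ethoxy-4-methoxy-6-{2-[(tert-butyldimethylsilyl)oxy]tridecyl}benzoate (racemic)
Conditions: MeI, K2CO3, acetone, 50 °C
Reagents that add atoms: iodomethane, CI
Why: Williamson etherification of the only free phenol (C4–OH), the C2 oxygen being already capped as its ethyl ether, so the two ring oxygens stay differentiated.

Step 8
Reactants: 18 tert-butyl 2-ethoxy-4-methoxy-6-{2-[(tert-butyldimethylsilyl)oxy]tridecyl}benzoate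
Product: 19 tert-butyl 2-ethoxy-6-(2-hydroxytridecyl)-4-methoxybenzoate (racemic)
Conditions: HF·pyridine, pyridine, THF, 0 → 20 °C
Reagents that add atoms: none
Why: Fluoride-mediated desilylation under non-basic conditions, in which no alkoxide is formed and the hindered tert-butyl ester should resist lactonisation onto the freed C2′ hydroxyl.

Step 9
Reactants: 19 tert-butyl 2-ethoxy-6-(2-hydroxytridecyl)-4-methoxybenzoate
Product: 20 tert-butyl 2-ethoxy-4-methoxy-6-(2-oxotridecyl)benzoate
Conditions: Dess–Martin periodinane, CH2Cl2, 0 → 20 °C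
Reagents that add atoms: none
Why: Dess–Martin oxidation of a secondary alcohol to the ketone under neutral conditions that the electron-rich arene and the tert-butyl ester tolerate, which also removes the only stereocentre.

Step 10
Reactants: 20 tert-butyl 2-ethoxy-4-methoxy-6-(2-oxotridecyl)benzoate
Product: 22 2-hydroxy-4-methoxy-6-(2-oxotridecyl)benzoic acid, via chloroborate chelate 21 (not isolated)
Conditions: BCl3 (1 M in CH2Cl2, 4 equiv), CH2Cl2, −78 → 0 °C; then H2O, 0 °C
Reagents that add atoms: none
Why: Chelation-controlled ether cleavage, in which BCl3 bridges the ester carbonyl and the ortho ether oxygen so that chloride dealkylates the C2 ethyl ether but not the unchelated C4 methyl ether, while the same Lewis acid ionises the tert-butyl ester and cold water hydrolyses chloroborate 21 to the salicylic acid.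

**Compound list**

1 | dodecanal | CCCCCCCCCCCC=O | starting material
2 | ethyl 2-(bromomethyl)acrylate | C=C(CBr)C(=O)OCC | starting material
3 | [2-(ethoxycarbonyl)prop-2-en-1-yl]zinc bromide | CCOC(=O)C(=C)C[Zn]Br | intermediate
4 | ethyl 4-hydroxy-2-methylidenepentadecanoate (racemic) | CCCCCCCCCCCC(O)CC(=C)C(=O)OCC | intermediate
5 | ethyl 4-[(tert-butyldimethylsilyl)oxy]-2-methylidenepentadecanoate (racemic) | CCCCCCCCCCCC(O[Si](C)(C)C(C)(C)C)CC(=C)C(=O)OCC | intermediate
6 | 4-[(tert-butyldimethylsilyl)oxy]-2-methylidenepentadecanoic acid (racemic) | CCCCCCCCCCCC(O[Si](C)(C)C(C)(C)C)CC(=C)C(=O)O | intermediate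
7 | potassium tert-butyl malonate (potassium 3-tert-butoxy-3-oxopropanoate) | CC(C)(C)OC(=O)CC(=O)[O-].[K+] | starting material
8 | 1-{4-[(tert-butyldimethylsilyl)oxy]-2-methylidenepentadecanoyl}imidazole (racemic) | CCCCCCCCCCCC(O[Si](C)(C)C(C)(C)C)CC(=C)C(=O)n1ccnc1 | intermediate
9 | 2-(tert-butoxycarbonyl)-6-[(tert-butyldimethylsilyl)oxy]-4-methylidene-3-oxoheptadecanoic acid (present as its magnesium chelate; mixture of stereoisomers) | CCCCCCCCCCCC(O[Si](C)(C)C(C)(C)C)CC(=C)C(=O)C(C(=O)O)C(=O)OC(C)(C)C | intermediate
10 | tert-butyl 6-[(tert-butyldimethylsilyl)oxy]-4-methylidene-3-oxoheptadecanoate (racemic) | CCCCCCCCCCCC(O[Si](C)(C)C(C)(C)C)CC(=C)C(=O)CC(=O)OC(C)(C)C | intermediate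
11 | tert-butyl 6-[(tert-butyldimethylsilyl)oxy]-2-diazo-4-methylidene-3-oxoheptadecanoate (racemic) | CCCCCCCCCCCC(O[Si](C)(C)C(C)(C)C)CC(=C)C(=O)C(=[N+]=[N-])C(=O)OC(C)(C)C | intermediate
12 | ethoxyacetylene | C#COCC | starting material
13 | tert-butyl 5-[(tert-butyldimethylsilyl)oxy]-3-methylidene-2-(oxomethylidene)hexadecanoate (racemic) | CCCCCCCCCCCC(O[Si](C)(C)C(C)(C)C)CC(=C)C(=C=O)C(=O)OC(C)(C)C | intermediate
14 | tert-butyl 2-ethoxy-4-oxo-1-{4-[(tert-butyldimethylsilyl)oxy]pentadec-1-en-2-yl}cyclobut-2-ene-1-carboxylate (mixture of diastereomers) | CCCCCCCCCCCC(O[Si](C)(C)C(C)(C)C)CC(=C)C1(C(=O)OC(C)(C)C)C(OCC)=CC1=O | intermediate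
15 | tert-butyl (2Z)-3-ethoxy-5-oxo-2-{4-[(tert-butyldimethylsilyl)oxy]pentadec-1-en-2-yl}penta-2,4-dienoate (alkenyl group cis to the ketene; racemic) | CCCCCCCCCCCC(O[Si](C)(C)C(C)(C)C)CC(=C)/C(C(=O)OC(C)(C)C)=C(OCC)\C=C=O | intermediate
16 | tert-butyl 6-ethoxy-4-oxo-2-{2-[(tert-butyldimethylsilyl)oxy]tridecyl}cyclohexa-1,5-diene-1-carboxylate (racemic) | CCCCCCCCCCCC(O[Si](C)(C)C(C)(C)C)CC1=C(C(=O)OC(C)(C)C)C(OCC)=CC(=O)C1 | intermediate
17 | tert-butyl 2-ethoxy-4-hydroxy-6-{2-[(tert-butyldimethylsilyl)oxy]tridecyl}benzoate (racemic) | CCCCCCCCCCCC(O[Si](C)(C)C(C)(C)C)Cc1cc(O)cc(OCC)c1C(=O)OC(C)(C)C | intermediate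
18 | tert-butyl 2-ethoxy-4-methoxy-6-{2-[(tert-butyldimethylsilyl)oxy]tridecyl}benzoate (racemic) | CCCCCCCCCCCC(O[Si](C)(C)C(C)(C)C)Cc1cc(OC)cc(OCC)c1C(=O)OC(C)(C)C | intermediate
19 | tert-butyl 2-ethoxy-6-(2-hydroxytridecyl)-4-methoxybenzoate (racemic) | CCCCCCCCCCCC(O)Cc1cc(OC)cc(OCC)c1C(=O)OC(C)(C)C | intermediate
20 | tert-butyl 2-ethoxy-4-methoxy-6-(2-oxotridecyl)benzoate | CCCCCCCCCCCC(=O)Cc1cc(OC)cc(OCC)c1C(=O)OC(C)(C)C | intermediate
21 | 2-chloro-7-methoxy-5-(2-oxotridecyl)-4H-1,3,2-benzodioxaborinin-4-one (chloroborate chelate of the salicylic acid) | CCCCCCCCCCCC(=O)Cc1cc(OC)cc2OB(Cl)OC(=O)c12 | intermediate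
22 | 2-hydroxy-4-methoxy-6-(2-oxotridecyl)benzoic acid | CCCCCCCCCCCC(=O)Cc1cc(OC)cc(O)c1C(=O)O | target

**Step count**

Total steps: 10. Longest linear sequence: 10 steps, from dodecanal 1 to 22.

**Steps most likely to fail**

1. Step 6 (proposed new method). The ester-bearing ketene may be diverted into [4+2] addition of the ynol ether across its O=C–C=C=O unit, may acylate the phenol as it forms, or the cyclobutenone may open mainly to the dienylketene isomer that cannot close. The fallback builds the same arene by a known Alder–Rickert aromatisation and sets out from dodecanal 1.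
   - Zn-mediated Barbier propargylation (propargyl bromide, Zn, THF/aq. NH4Cl) should give pentadec-1-yn-4-ol F1.
   - TBSCl/imidazole gives tert-butyldimethyl(pentadec-1-yn-4-yloxy)silane F2.
   - Lithiation (n-BuLi, THF, −78 °C) and trapping with Boc2O gives tert-butyl 5-[(tert-butyldimethylsilyl)oxy]hexadec-2-ynoate F3.
   - Heating F3 with 5,5-dimethyl-1,3-bis(trimethylsilyloxy)cyclohexa-1,3-diene at about 150 °C should give the [4+2] adduct tert-butyl 8,8-dimethyl-3-{2-[(tert-butyldimethylsilyl)oxy]tridecyl}-1,5-bis(trimethylsilyloxy)bicyclo[2.2.2]octa-2,5-diene-2-carboxylate F4. The nucleophilic diene terminus bonds to the alkyne carbon that carries the side chain.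
   - F4 loses 2-methylpropene by retro-[4+2] to give tert-butyl 2,4-bis(trimethylsilyloxy)-6-{2-[(tert-butyldimethylsilyl)oxy]tridecyl}benzoate F5.
   - Methanolysis (MeOH, cat. pyridinium p-toluenesulfonate) gives tert-butyl 2,4-dihydroxy-6-{2-[(tert-butyldimethylsilyl)oxy]tridecyl}benzoate F6.
   - MeI/K2CO3 in acetone should methylate only the C4 hydroxyl, the C2 hydroxyl being hydrogen-bonded to the ester, to give tert-butyl 2-hydroxy-4-methoxy-6-{2-[(tert-butyldimethylsilyl)oxy]tridecyl}benzoate F7.
   - EtI/Cs2CO3 in DMF at 50 °C ethylates the chelated phenol and comes back to the route at 18.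

2. Step 10. The liberated keto acid may cyclodehydrate to the enol lactone under the Lewis acid, the chelated ethyl ether may cleave too slowly so that the C4 methyl ether starts to go, or the salicylic acid may decarboxylate. The fallback uses the enol lactone on purpose as a protected form of the keto acid and sets out from 20.
   - TFA in CH2Cl2, then trifluoroacetic anhydride, should remove the tert-butyl group and close the ring to 8-ethoxy-6-methoxy-3-undecyl-1H-isochromen-1-one F8.
   - BCl3 in CH2Cl2 (−78 → 0 °C) cleaves the ethyl ether peri to the lactone carbonyl to give 8-hydroxy-6-methoxy-3-undecyl-1H-isochromen-1-one F9.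
   - Aqueous KOH in EtOH at 20 °C opens the enol lactone, and acidification at 0 °C to pH 3 comes back to the route at 22.

3. Step 4. Imidazole or the malonate may add in conjugate fashion to the activated acrylate, and the alkenyl β-keto ester may oligomerise before diazo transfer. The fallback makes the C2–C3 bond by aldol addition of a diazo ester and sets out from 5.
   - i-Bu2AlH in CH2Cl2 at −78 °C gives 4-[(tert-butyldimethylsilyl)oxy]-2-methylidenepentadecan-1-ol F10.
   - MnO2 in CH2Cl2 gives 4-[(tert-butyldimethylsilyl)oxy]-2-methylidenepentadecanal F11.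
   - tert-Butyl diazoacetate with catalytic DBU in MeCN adds to the aldehyde to give tert-butyl 6-[(tert-butyldimethylsilyl)oxy]-2-diazo-3-hydroxy-4-methylideneheptadecanoate F12.
   - Dess–Martin oxidation of the carbinol comes back to the route at 11, so steps 3 to 5 are not needed.

**Further compounds**

F1 | step 6 | pentadec-1-yn-4-ol (racemic) | CCCCCCCCCCCC(O)CC#C
F2 | step 6 | tert-butyldimethyl(pentadec-1-yn-4-yloxy)silane (racemic) | CCCCCCCCCCCC(O[Si](C)(C)C(C)(C)C)CC#C
F3 | step 6 | tert-butyl 5-[(tert-butyldimethylsilyl)oxy]hexadec-2-ynoate (racemic) | CCCCCCCCCCCC(O[Si](C)(C)C(C)(C)C)CC#CC(=O)OC(C)(C)C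
F4 | step 6 | tert-butyl 8,8-dimethyl-3-{2-[(tert-butyldimethylsilyl)oxy]tridecyl}-1,5-bis(trimethylsilyloxy)bicyclo[2.2.2]octa-2,5-diene-2-carboxylate (mixture of diastereomers) | C[Si](C)(C)OC12C=C(O[Si](C)(C)C)C(C(C)(C)C1)C(CC(O[Si](C)(C)C(C)(C)C)CCCCCCCCCCC)=C2C(=O)OC(C)(C)C
F5 | step 6 | tert-butyl 2,4-bis(trimethylsilyloxy)-6-{2-[(tert-butyldimethylsilyl)oxy]tridecyl}benzoate (racemic) | CCCCCCCCCCCC(O[Si](C)(C)C(C)(C)C)Cc1cc(O[Si](C)(C)C)cc(O[Si](C)(C)C)c1C(=O)OC(C)(C)C
F6 | step 6 | tert-butyl 2,4-dihydroxy-6-{2-[(tert-butyldimethylsilyl)oxy]tridecyl}benzoate (racemic) | CCCCCCCCCCCC(O[Si](C)(C)C(C)(C)C)Cc1cc(O)cc(O)c1C(=O)OC(C)(C)C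
F7 | step 6 | tert-butyl 2-hydroxy-4-methoxy-6-{2-[(tert-butyldimethylsilyl)oxy]tridecyl}benzoate (racemic) | CCCCCCCCCCCC(O[Si](C)(C)C(C)(C)C)Cc1cc(OC)cc(O)c1C(=O)OC(C)(C)C
F8 | step 10 | 8-ethoxy-6-methoxy-3-undecyl-1H-isochromen-1-one | CCCCCCCCCCCC1=Cc2cc(OC)cc(OCC)c2C(=O)O1
F9 | step 10 | 8-hydroxy-6-methoxy-3-undecyl-1H-isochromen-1-one | CCCCCCCCCCCC1=Cc2cc(OC)cc(O)c2C(=O)O1
F10 | step 4 | 4-[(tert-butyldimethylsilyl)oxy]-2-methylidenepentadecan-1-ol (racemic) | CCCCCCCCCCCC(O[Si](C)(C)C(C)(C)C)CC(=C)CO
F11 | step 4 | 4-[(tert-butyldimethylsilyl)oxy]-2-methylidenepentadecanal (racemic) | CCCCCCCCCCCC(O[Si](C)(C)C(C)(C)C)CC(=C)C=O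
F12 | step 4 | tert-butyl 6-[(tert-butyldimethylsilyl)oxy]-2-diazo-3-hydroxy-4-methylideneheptadecanoate (mixture of diastereomers) | CCCCCCCCCCCC(O[Si](C)(C)C(C)(C)C)CC(=C)C(O)C(=[N+]=[N-])C(=O)OC(C)(C)C
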